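**Retrosynthetic overview**
1. No ring is formed: the benzene ring is bought as 5-bromovanillin (1), and the target has no stereocentre to set.
2. Substitution pattern: a second C–Br is placed para to the OMe group (1 to 2), then the O–Me bond is cleaved through borate 3 to give catechol aldehyde 4.
3. Key disconnection: the benzylic CH2–N bond, not the amide N–C(=O) bond. Aldehyde 4 and the intact primary amide succinamic acid (5) are joined by reductive amidation through hemiaminal 6 and N-acyliminium 7 to give target 8.
4. This avoids the benzylamine, any oxime or azide reduction next to two aryl bromides, and all protecting groups (3 steps).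

Assumption: the target SMILES has no stereocentre and no stereogenic double bond, so it is achiral and "single enantiomer" requires no stereocontrol.

**Route**

Step 1
Reactants: 1 5-bromovanillin (3-bromo-4-hydroxy-5-methoxybenzaldehyde)
Product: 2 2,3-dibromo-4-hydroxy-5-methoxybenzaldehyde (5,6-dibromovanillin)
Conditions: Br2 (1.3 equiv), Fe powder (5 mol%), NaOAc (1.5 equiv), AcOH, 23 °C then 60 °C
Reagents that add atoms: bromine, BrBr
Why: Electrophilic aromatic bromination (SEAr, FeBr3 formed in situ) goes to the only well-activated open position, para to the OMe group, because the position ortho to the free OH is already brominated and the other open site is squeezed between OMe and CHO; no stereocentre is formed.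

Step 2
Reactants: 2 2,3-dibromo-4-hydroxy-5-methoxybenzaldehyde
Product: 4 2,3-dibromo-4,5-dihydroxybenzaldehyde, via cyclic aryl bromoborate 3 (not isolated)
Conditions: BBr3 (3 equiv), CH2Cl2, −78 °C to 23 °C; then H2O, 0 °C
Reagents that add atoms: none
Why: Lewis-acid aryl methyl ether cleavage (BBr3 O-demethylation) works because the neighbouring free phenol anchors boron and bromide attacks the methyl carbon by SN2 to give the cyclic catechol borate, which water hydrolyses, while the aryl bromides and the aldehyde are untouched; no stereocentre is formed.

Step 3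
Reactants: 4 2,3-dibromo-4,5-dihydroxybenzaldehyde; 5 succinamic acid (4-amino-4-oxobutanoic acid)
Product: 8 4-[(2,3-dibromo-4,5-dihydroxybenzyl)amino]-4-oxobutanoic acid (the target), via N-acyl hemiaminal 6 (not isolated), via N-acyliminium ion 7 (not isolated)
Conditions: 5 (3 equiv), TFA (10 equiv), MeCN, 23 °C, 1 h; then Et3SiH (3 equiv, slow addition), 23 °C to 50 °C
Reagents that add atoms: none
Why: Reductive amidation (reductive N-alkylation of a primary amide by ionic hydrogenation with Et3SiH/TFA) works because the amide nitrogen adds to the aldehyde, TFA ionises the hemiaminal to an N-acyliminium ion strongly stabilised by the para hydroxyl, and Et3SiH delivers hydride to that cation; the aryl bromides, the catechol and the carboxylic acid are inert, and the new sp3 carbon is a CH2, so no stereocentre arises.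

**Compound list**
1 | 5-bromovanillin (3-bromo-4-hydroxy-5-methoxybenzaldehyde) | COc1cc(C=O)cc(Br)c1O | starting material
2 | 2,3-dibromo-4-hydroxy-5-methoxybenzaldehyde (5,6-dibromovanillin) | COc1cc(C=O)c(Br)c(Br)c1O | intermediate
3 | cyclic aryl bromoborate, 2,6,7-tribromo-1,3,2-benzodioxaborole-5-carbaldehyde (not isolated) | O=Cc1cc2OB(Br)Oc2c(Br)c1Br | intermediate
4 | 2,3-dibromo-4,5-dihydroxybenzaldehyde | O=Cc1cc(O)c(O)c(Br)c1Br | intermediate
5 | succinamic acid (4-amino-4-oxobutanoic acid) | NC(=O)CCC(=O)O | starting material
6 | N-acyl hemiaminal, 4-{[(2,3-dibromo-4,5-dihydroxyphenyl)(hydroxy)methyl]amino}-4-oxobutanoic acid, racemic (not isolated) | OC(NC(=O)CCC(=O)O)c1cc(O)c(O)c(Br)c1Br | intermediate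
7 | N-acyliminium ion, (E)-N-(3-carboxypropanoyl)-1-(2,3-dibromo-4,5-dihydroxyphenyl)methaniminium, trifluoroacetate counter-ion (not isolated) | O=C(O)CCC(=O)/[NH+]=C/c1cc(O)c(O)c(Br)c1Br | intermediate
8 | 4-[(2,3-dibromo-4,5-dihydroxybenzyl)amino]-4-oxobutanoic acid (CNP0116984.0, achiral) | O=C(O)CCC(=O)NCc1cc(O)c(O)c(Br)c1Br | target

**Summary**
Total step count: 3.
Longest linear sequence: 3 steps (1 to 2 to 4 to 8).

**Steps most likely to fail, with fallbacks**

Step 3 (highest risk). Et3SiH/TFA may reduce the electron-rich aldehyde to the benzylic alcohol or the methylarene faster than the amide condenses, or the hemiaminal/bis-amide may ionise poorly. The fallback abandons the benzylic C–N disconnection and returns to N-acylation logic. It sets out from 4 and comes back at 8. Compound 4 is condensed with NH2OH·HCl and NaOAc in EtOH to give (E)-2,3-dibromo-4,5-dihydroxybenzaldehyde oxime F1. F1 is reduced with Zn dust in AcOH at 23 °C (no Pd/H2, to keep both C–Br bonds) to 5-(aminomethyl)-3,4-dibromobenzene-1,2-diol F2. F2 is N-acylated by ring opening of succinic anhydride (Et3N, DMF, 0 °C to 23 °C, under argon) to give 8.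

Step 1. Over-bromination, ipso-bromodeformylation para to the phenol, or a regioisomer mixture could erode the yield. The fallback reverses the order of events so that a catechol, not a guaiacol, directs the second bromine. It sets out from 1 and comes back at 4. Compound 1 is O-demethylated with BBr3 in CH2Cl2 to give 3-bromo-4,5-dihydroxybenzaldehyde F3. F3 is brominated with Br2 (1.05 equiv) in AcOH at 23 °C, para to the 5-OH, to give 4 directly.

Step 2. BBr3 may attack or complex the aldehyde (gem-dibromide, tars), or the polar catechol aldehyde may be hard to recover. The fallback moves the deprotection to the end, onto a substrate with no aldehyde. It sets out from 2 and comes back at 8. Compound 2 undergoes the same reductive amidation with 5 (TFA, Et3SiH, MeCN) to give 4-[(2,3-dibromo-4-hydroxy-5-methoxybenzyl)amino]-4-oxobutanoic acid F4. F4 is O-demethylated with BBr3 (5 equiv, CH2Cl2, −78 °C to 23 °C, then H2O) to give 8.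

**Further compounds**
F1 | step 3 | (E)-2,3-dibromo-4,5-dihydroxybenzaldehyde oxime | O/N=C/c1cc(O)c(O)c(Br)c1Br
F2 | step 3 | 5-(aminomethyl)-3,4-dibromobenzene-1,2-diol | NCc1cc(O)c(O)c(Br)c1Br
F3 | step 1 | 3-bromo-4,5-dihydroxybenzaldehyde | O=Cc1cc(O)c(O)c(Br)c1
F4 | step 2 | 4-[(2,3-dibromo-4-hydroxy-5-methoxybenzyl)amino]-4-oxobutanoic acid | COc1cc(CNC(=O)CCC(=O)O)c(Br)c(Br)c1O
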